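**Strategy.** Everything hinges on disconnecting ring B from ring A at C8a–C1 and C4a–C4. The four non-fusion carbons of ring B (C1 to C4) form an unbroken chain with the side chain on C2, which maps onto C2 to C5 of a 3-substituted furan, and ring A is a 3,6-dimethoxybenzyne whose symmetry removes any orientation problem. A single aryne–furan [4+2] cycloaddition therefore makes both bonds and closes ring B as an oxygen-bridged dihydronaphthalene. Its furan partner is the enantiopure (R)-configured silyl ether, whose C1' centre is set beforehand by catalytic ketone reduction. Bridge opening with para-oxidation, ester formation and oxidative demethylation finish the synthesis.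

Key step: step 5

Remark on the chemistry: the cycloaddition should give both cis-bridged bridgehead epimers of the adduct. They have the same constitution and react alike, so they are carried together under the single number 14, which is named and drawn as the (1S,4R) isomer. Its (1R,4S) epimer is CC(C)=CC[C@@H](O[Si](C)(C)C(C)(C)C)C1=C[C@@H]2O[C@H]1c3c(OC)ccc(OC)c23. TBS = tert-butyldimethylsilyl. The naphthazarin is drawn as the tautomer given in the target structure.

**Step 1**
Reactants: 1 4-methylpent-3-enoic acid
Product: 3 N-methoxy-N,4-dimethylpent-3-enamide, via acyl imidazole 2 (not isolated)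
Conditions: 1,1'-carbonyldiimidazole (1.1 equiv), CH2Cl2, 0 °C → rt; then MeNH(OMe)·HCl (1.2 equiv), rt
Reagents that add atoms: N,O-dimethylhydroxylamine hydrochloride, CNOC.Cl
Why: Weinreb amide formation through the acyl imidazole is a neutral amidation that should leave the β,γ-alkene in place.

**Step 2**
Reactants: 4 3-bromofuran; 3 N-methoxy-N,4-dimethylpent-3-enamide
Product: 7 1-(furan-3-yl)-4-methylpent-3-en-1-one, via 3-lithiofuran 5 (not isolated), via lithium hemiaminal alkoxide 6 (not isolated)
Conditions: 4 (1.25 equiv), n-BuLi (1.2 equiv), THF, −78 °C; then 3 (1.0 equiv), −78 → −40 °C; sat. aq NH4Cl at −78 °C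
Reagents that add atoms: none
Why: Bromine–lithium exchange followed by Weinreb ketone synthesis should stop at the chelated tetrahedral adduct, so the β,γ-unsaturated ketone is released only on cold, nearly neutral quench and should not slip into conjugation.

**Step 3**
Reactants: 7 1-(furan-3-yl)-4-methylpent-3-en-1-one
Product: 9 (1R)-1-(furan-3-yl)-4-methylpent-3-en-1-ol, via catechol borate ester 8 (not isolated)
Conditions: (3aS)-1-methyl-3,3-diphenyltetrahydro-1H,3H-pyrrolo[1,2-c][1,3,2]oxazaborole [(S)-Me-CBS] (0.15 equiv), catecholborane (1.8 equiv), toluene, −78 °C; then MeOH, 1 M aq NaOH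
Reagents that add atoms: none
Why: Corey–Bakshi–Shibata reduction with the furyl ring as the large and the CH2 chain as the small substituent should give the (R)-carbinol in the same sense as acetophenone gives (R)-1-phenylethanol, and catecholborane at −78 °C should not hydroborate the trisubstituted alkene.

**Step 4**
Reactants: 9 (1R)-1-(furan-3-yl)-4-methylpent-3-en-1-ol
Product: 10 tert-butyl{[(1R)-1-(furan-3-yl)-4-methylpent-3-en-1-yl]oxy}dimethylsilane
Conditions: TBSCl (1.2 equiv), imidazole (2.5 equiv), DMF, rt
Reagents that add atoms: tert-butyldimethylsilyl chloride, CC(C)(C)[Si](C)(C)Cl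
Why: Imidazole-promoted silyl ether formation occurs at oxygen only, so the C1' configuration is retained and the alcohol is masked against the strong base of step 5.

**Step 5**
Reactants: 10 tert-butyl{[(1R)-1-(furan-3-yl)-4-methylpent-3-en-1-yl]oxy}dimethylsilane; 11 2-bromo-1,4-dimethoxybenzene
Product: 14 (1S,4R)-2-[(1R)-1-(TBS-oxy)-4-methylpent-3-en-1-yl]-5,8-dimethoxy-1,4-dihydro-1,4-epoxynaphthalene, via aryllithium 12 (not isolated), via 3,6-dimethoxybenzyne 13 (not isolated)
Conditions: 10 (1.0 equiv), 11 (2.0 equiv), LiN(iPr)2 (commercial solution, 2.2 equiv, added slowly), THF, −78 °C → rt; chromatography on Et3N-deactivated silica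
Reagents that add atoms: none
Why: LiN(iPr)2 removes the hydrogen of 11 that lies between the bromine-bearing and a methoxy-bearing carbon to give aryllithium 12, which loses LiBr on warming to give the symmetric aryne 13; the furan ring of 10 then adds as the 4π component across its C2 and C5 in a concerted suprafacial [4+2] cycloaddition, forming C8a–C1 and C4a–C4 together. The closest known reaction type is the aryne–furan Diels–Alder reaction, the standard entry to 1,4-epoxy-1,4-dihydronaphthalenes. Ring B, the only ring formed, closes by this intermolecular cycloaddition as a six-membered carbocycle that carries the furan oxygen as a one-atom bridge. The two new bridgehead stereocentres C1 and C4 are necessarily cis across the bridge because the addition is concerted, whereas their sense relative to C1' is uncontrolled, so 14 should form as both bridgehead epimers, which is harmless because both centres become sp2 in step 6. No regioselectivity is needed because the aryne is symmetric; what is needed is chemoselectivity for the furan diene over the amide base, the trisubstituted alkene and the strained alkene of the product, which the high diene reactivity of furans towards arynes and slow aryne generation in the presence of 10 should secure. The C1' hydrogen is not acidic enough for LiN(iPr)2 and the oxygen is masked as a silyl ether, so that stereocentre should pass unchanged.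

**Step 6**
Reactants: 14 (1S,4R)-2-[(1R)-1-(TBS-oxy)-4-methylpent-3-en-1-yl]-5,8-dimethoxy-1,4-dihydro-1,4-epoxynaphthalene (both bridgehead epimers)
Product: 17 2-[(1R)-1-(TBS-oxy)-4-methylpent-3-en-1-yl]-5,8-dimethoxynaphthalene-1,4-dione, via 2-substituted naphthol 15 (not isolated), via 3-substituted naphthol 16 (not isolated)
Conditions: CF3CO2H (0.1 equiv), CH2Cl2, 0 °C; solid NaHCO3, solvent exchanged for acetone without purification; then (KSO3)2NO (2.5 equiv), aq KH2PO4, 0 °C → rt
Reagents that add atoms: potassium nitrosodisulfonate, [K+].[K+].[O]N(S(=O)(=O)[O-])S(=O)(=O)[O-]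
Why: Acid-catalysed isomerisation of the 1,4-epoxy-1,4-dihydronaphthalene (bridge protonation, C–O ionisation to a cation stabilised by the methoxy-bearing ring, hydride shift and tautomerisation) should aromatise ring B to naphthol 15 or 16 according to which bridgehead C–O bond breaks, and Teuber oxidation of the air-sensitive crude naphthols then places the new oxygen on the free position para to either phenol, so both should converge on the single 1,4-quinone while the dimethoxy ring, the alkene, the silyl ether and C1' take no part.

**Step 7**
Reactants: 17 2-[(1R)-1-(TBS-oxy)-4-methylpent-3-en-1-yl]-5,8-dimethoxynaphthalene-1,4-dione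
Product: 18 2-[(1R)-1-hydroxy-4-methylpent-3-en-1-yl]-5,8-dimethoxynaphthalene-1,4-dione
Conditions: HF·pyridine, pyridine, THF, 0 °C → rt
Reagents that add atoms: none
Why: Fluoride-driven desilylation cleaves only the Si–O bond under buffered, non-basic conditions that spare the base-sensitive quinone, so C1' keeps its configuration.

**Step 8**
Reactants: 18 2-[(1R)-1-hydroxy-4-methylpent-3-en-1-yl]-5,8-dimethoxynaphthalene-1,4-dione
Product: 19 (1R)-1-(5,8-dimethoxy-1,4-dioxo-1,4-dihydronaphthalen-2-yl)-4-methylpent-3-en-1-yl 3-methylbutanoate
Conditions: 3-methylbutanoic acid (1.5 equiv), N,N'-dicyclohexylcarbodiimide (1.5 equiv), 4-(dimethylamino)pyridine (0.1 equiv), CH2Cl2, 0 °C → rt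
Reagents that add atoms: 3-methylbutanoic acid, CC(C)CC(=O)O
Why: Steglich esterification acylates the secondary alcohol at oxygen under nearly neutral conditions, so the ester should form with retention at C1' and without base-induced redox isomerisation of the hydroxyalkyl quinone.

**Step 9**
Reactants: 19 (1R)-1-(5,8-dimethoxy-1,4-dioxo-1,4-dihydronaphthalen-2-yl)-4-methylpent-3-en-1-yl 3-methylbutanoate
Product: 21 isovalerylshikonin [(1R)-1-(5,8-dihydroxy-1,4-dioxo-1,4-dihydronaphthalen-2-yl)-4-methylpent-3-en-1-yl 3-methylbutanoate], via naphthodiquinone 20 (not isolated)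
Conditions: AgO (4 equiv), 6 M HNO3, acetone, rt, a few minutes; then CHCl3 and aq Na2S2O4 (1.1 equiv), 0 °C
Reagents that add atoms: water, O
Why: Oxidative demethylation of the 1,4-dimethoxyarene ring by divalent silver gives the 1,4,5,8-tetrone, and its two-electron reduction by Na2S2O4 in the work-up should give the naphthazarin, the ester-protected side chain being the form expected to tolerate this short acidic oxidation.

**Compound list**

1 | 4-methylpent-3-enoic acid | CC(C)=CCC(=O)O | starting material
2 | 1-(1H-imidazol-1-yl)-4-methylpent-3-en-1-one (acyl imidazole) | CC(C)=CCC(=O)n1ccnc1 | intermediate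
3 | N-methoxy-N,4-dimethylpent-3-enamide | CC(C)=CCC(=O)N(C)OC | intermediate
4 | 3-bromofuran | Brc1ccoc1 | starting material
5 | 3-lithiofuran | [Li]c1ccoc1 | intermediate
6 | lithium 1-(furan-3-yl)-1-[methoxy(methyl)amino]-4-methylpent-3-en-1-olate (racemic tetrahedral adduct) | CC(C)=CCC(O[Li])(N(C)OC)c1ccoc1 | intermediate
7 | 1-(furan-3-yl)-4-methylpent-3-en-1-one | CC(C)=CCC(=O)c1ccoc1 | intermediate
8 | 2-{[(1R)-1-(furan-3-yl)-4-methylpent-3-en-1-yl]oxy}-1,3,2-benzodioxaborole | CC(C)=CC[C@@H](OB1Oc2ccccc2O1)c1ccoc1 | intermediate
9 | (1R)-1-(furan-3-yl)-4-methylpent-3-en-1-ol | CC(C)=CC[C@@H](O)c1ccoc1 | intermediate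
10 | tert-butyl{[(1R)-1-(furan-3-yl)-4-methylpent-3-en-1-yl]oxy}dimethylsilane | CC(C)=CC[C@@H](O[Si](C)(C)C(C)(C)C)c1ccoc1 | intermediate
11 | 2-bromo-1,4-dimethoxybenzene | COc1ccc(OC)c(Br)c1 | starting material
12 | 2-bromo-3-lithio-1,4-dimethoxybenzene | COc1ccc(OC)c(Br)c1[Li] | intermediate
13 | 3,6-dimethoxybenzyne (1,2-didehydro-3,6-dimethoxybenzene) | COC1=CC=C(OC)C#C1 | intermediate
14 | (1S,4R)-2-[(1R)-1-{[tert-butyl(dimethyl)silyl]oxy}-4-methylpent-3-en-1-yl]-5,8-dimethoxy-1,4-dihydro-1,4-epoxynaphthalene (drawn isomer; the (1R,4S) bridgehead epimer is carried under the same number) | CC(C)=CC[C@@H](O[Si](C)(C)C(C)(C)C)C1=C[C@H]2O[C@@H]1c3c(OC)ccc(OC)c23 | intermediate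
15 | 2-[(1R)-1-{[tert-butyl(dimethyl)silyl]oxy}-4-methylpent-3-en-1-yl]-5,8-dimethoxynaphthalen-1-ol | CC(C)=CC[C@@H](O[Si](C)(C)C(C)(C)C)c1ccc2c(OC)ccc(OC)c2c1O | intermediate
16 | 3-[(1R)-1-{[tert-butyl(dimethyl)silyl]oxy}-4-methylpent-3-en-1-yl]-5,8-dimethoxynaphthalen-1-ol | CC(C)=CC[C@@H](O[Si](C)(C)C(C)(C)C)c1cc(O)c2c(OC)ccc(OC)c2c1 | intermediate
17 | 2-[(1R)-1-{[tert-butyl(dimethyl)silyl]oxy}-4-methylpent-3-en-1-yl]-5,8-dimethoxynaphthalene-1,4-dione | CC(C)=CC[C@@H](O[Si](C)(C)C(C)(C)C)C1=CC(=O)c2c(OC)ccc(OC)c2C1=O | intermediate
18 | 2-[(1R)-1-hydroxy-4-methylpent-3-en-1-yl]-5,8-dimethoxynaphthalene-1,4-dione | CC(C)=CC[C@@H](O)C1=CC(=O)c2c(OC)ccc(OC)c2C1=O | intermediate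
19 | (1R)-1-(5,8-dimethoxy-1,4-dioxo-1,4-dihydronaphthalen-2-yl)-4-methylpent-3-en-1-yl 3-methylbutanoate | CC(C)=CC[C@@H](OC(=O)CC(C)C)C1=CC(=O)c2c(OC)ccc(OC)c2C1=O | intermediate
20 | (1R)-4-methyl-1-(1,4,5,8-tetraoxo-1,4,5,8-tetrahydronaphthalen-2-yl)pent-3-en-1-yl 3-methylbutanoate | CC(C)=CC[C@@H](OC(=O)CC(C)C)C1=CC(=O)C2=C(C1=O)C(=O)C=CC2=O | intermediate
21 | isovalerylshikonin, (1R)-1-(5,8-dihydroxy-1,4-dioxo-1,4-dihydronaphthalen-2-yl)-4-methylpent-3-en-1-yl 3-methylbutanoate | CC(C)=CC[C@@H](OC(=O)CC(C)C)C1=CC(=O)c2c(O)ccc(O)c2C1=O | target

**Totals.** Total step count: 9. Longest linear sequence: 9 steps (1 → 21).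

**Steps most likely to fail**

Step 5. With the furan as the limiting partner, the aryne may be consumed by the amide base, by diisopropylamine or by the strained alkene of the product, and the furan may be metallated before it can react. The fallback sets out from 11 and 10 and comes back at 14. Bromide 11 would be lithiated with LiN(iPr)2 at −78 °C and quenched cold with I2 to give 2-bromo-3-iodo-1,4-dimethoxybenzene F1. Addition of n-BuLi to F1 and 10 in toluene–THF at −78 °C would effect iodine–lithium exchange and regenerate aryllithium 12 with no amine or amide present. Warming would then release aryne 13 for capture by a near-stoichiometric amount of 10.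

Step 6. Once ring B is an electron-rich naphthol, the acid may ionise the benzylic C1'–O bond, which would cause loss of the silyloxy group, racemisation or cation–alkene side reactions. The fallback sets out from 14 and comes back at 17. The bridge would be opened under neutral conditions with catalytic [Rh(CO)2Cl]2 (monovalent rhodium) in CHCl3 at rt, through metal insertion into the allylic C–O bond followed by hydride migration, not through a free carbocation. The crude naphthols 15 and 16 would be oxidised at once with (KSO3)2NO without isolation. It makes no new compound (F0).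

Step 9. The trisubstituted alkene may be oxidised or the ester hydrolysed in the AgO/HNO3 medium, and excess dithionite may reduce the product further with expulsion of the C1' acyloxy group. The fallback sets out from 19 and comes back at 21. It is a non-oxidative, chelation-directed ether cleavage with BCl3 in CH2Cl2 at −78 °C: boron binds each peri-methoxy oxygen together with the neighbouring quinone carbonyl, chloride removes the methyl group as chloromethane, and aqueous work-up releases the naphthazarin 21. It makes no new compound (F0).

**Further compounds**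

F1 | step 5 | 2-bromo-3-iodo-1,4-dimethoxybenzene | COc1ccc(OC)c(I)c1Br
F0 | step 6 | none | none
F0 | step 9 | none | none
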